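All runs were generated by integration from invented constants; scatter was added.

The product I want is complex with one exchanged, and I must know when to stop this flask.

in all of them: starting complex 0.50 M; gas 200 mM (held)

| run | remark | time |
|---|---|---|
| theta | the very flask that is asked about, followed so far |  |
| flask |  | 15 d |

- theta (time / h: complex with one exchanged / %, complex with three exchanged / %): 2.50: 1.0, 0.2; 4.00: 3.3, 0.2; 5.00: 4.3, 1.1; 8.00: 7.1, 0.2; 12.0: 10.3, 0.4; 20.0: 14.5, 0; 30.0: 13.4, 0

(standard deviation of a reading: 0.5 percentage points)

- at the start none of the gas is in solution

1. time up to 15 d at which complex with one exchanged stands highest
2. the amount of complex with one exchanged, in percent of the starting complex charged, at that time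
3. earliest time at which at least nineteen twentieths of that best amount are there, in d
4. latest time at which they still are, in d

An intermediate stands highest where making crosses use. If use is first order, use is the amount divided by one time. So I take the holding time, the highest reading divided by the early climb, as my estimate of that time. The climb between 4.00 h and 12.0 h is 0.210 d⁻¹ of the charge. The highest reading, 14.5%, then gives 0.690 d, a half-life of 0.479 d.

But is there a fall at all? The last reading lies 1.1 percentage points lower, about twice the scatter, and that is weak. A reversible stop is my other candidate. And complex with three exchanged reads 0% at 30.0 h, so that last reading does not show where the material goes. The climb itself stands firmer: it rests on a rise of 7 points against 0.5 points per reading. I keep first-order use as my estimate. I put the peak between 20.0 h and 30.0 h. I assume that making still runs past the peak, so as a rough guess I put the latest time asked for one half-life after the last reading, at 1.73 d.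

The forecast says 14.5% at 2 d, with the earliest time asked for at 0.75 d and the latest at 8 d, on the ground that “Any onward leak must be slow, at most about 0.002/h”. My reckoning gives a first-order use of 0.0604 h⁻¹, so we part on the latest time.

The flask gives 14.5% at 1.13 d, with the earliest time asked for at 0.793 d and the latest at 1.66 d.

    complex with one exchanged + incoming ligand ⇌ leaving ligand + complex with two exchanged (K = 1.40, k = 0.00540 L mol⁻¹ min⁻¹)
    complex with one exchanged → side product (k = 0.00110 min⁻¹)
    starting complex + incoming ligand ⇌ leaving ligand + complex with one exchanged (K = 1.50, k = 0.0110 L mol⁻¹ min⁻¹)
    gas ⇌ incoming ligand, rate k4*(csat - [incoming ligand]) (kL = 9.10 × 10⁻⁴ min⁻¹)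
    complex with two exchanged + incoming ligand ⇌ leaving ligand + complex with three exchanged (K = 0.990, k = 0.0150 L mol⁻¹ min⁻¹)

At 1.72 d making stands at 0.908 of use, so the crossing is past. With complex with one exchanged held at 14.5%, the holding time gives 7.8 points of side product between 1.13 d and 1.50 d; this flask goes from 17.7% to 26.1%.

In the flask left until 10 d, the holding time of 0.690 d is short against that reading time, so the peak should fall inside the run. Computed, that flask reaches 14.5% and ends with 0.707% of complex with one exchanged.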